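The constants used here are invented; what happens was integrated by code.

**Your question.** Substrate is conserved: what leaves its free form stands in free target, in idle adduct (one counts as two) or in over-reaction product, and this balance with one level of target lets me test your hunch that dosing wins.

    substrate + partner → target, rate k1*[substrate]*[partner]^0.5 (k1 = 0.0012 M⁻⁰·⁵ min⁻¹)
    substrate + target ⇌ idle adduct, settled at all times (K2 = 6.9 M⁻¹)
    partner + target → over-reaction product (k3 = 0.071 M⁻¹ min⁻¹)

| setting | teal | red | green | ochre |
|---|---|---|---|---|
| substrate | 0.10 M | 0.10 M | 0.10 M | 0.10 M |
| partner | 0.130 M (fed, over 16.0 h) | 0.130 M | 0.130 M | 0.130 M |
| time | 20 h |  | 20 h | 20 h |
| remark | a stirred flask in which partner is dosed at a steady rate over 16.0 h without added volume, worked up at 20 h | a single well-mixed tank run continuously and read at steady state, 20 h in it on average | a tube with plug flow, the mixed feed as stated, residence time 20 h | a closed flask charged with all of it at once and left for 20 h |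

- the set-up with the highest share of target in all that became target or over-reaction product, at the outlet or at the end ("none" if the first two lie within 2 percentage points) (teal / red / green / ochre / none)
- share of target in all that became target or over-reaction product, at the outlet or at the end, teal
- share of target in all that became target or over-reaction product, at the outlet or at the end, red
- share of target in all that became target or over-reaction product, at the outlet or at the end, green
- share of target in all that became target or over-reaction product, at the outlet or at the end, ochre

- a species is counted by the substrate in it: one idle adduct counts as two
- amounts and yields of target count idle adduct too
- the stated concentrations are those of everything mixed, before any reaction; amounts are the same in each set-up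
- the feed brings no volume worth counting
- in an amount of target, one idle adduct counts as one target
- run time (teal): 20 h

**The hold.** My zero is the even case, and I call the hold the level of free target at which over-reaction removes it as fast as formation makes it: the formation constant times c(substrate), over the over-reaction constant times the root of c(partner), or 0.00469 M at the charges. In ochre, free target has a half-life by over-reaction alone of 1.3 h as charged, short against 20 h, so I let it ride on this quasi-steady level, which scales as substrate left over the root of partner left.

**My numbers.** In ochre, with partner held as charged, substrate falls to 59.5%, and at about two partners per substrate turned over, partner falls to 37.7%. The hold there is 0.00454 M, and the adduct balance and the substrate count give a share of 16.6%, which I also take for green, since plug flow runs like the closed flask. In teal, the root of a ramping partner averages 0.667 of its top value during the feed, so substrate ends at 68.3%, partner at 51.3%, the hold at 0.00447 M and the share at 22.3%, higher than ochre. I leave red unreckoned.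

**The check.** The forecast names teal, with teal 22.5%, red 18.2%, green 17% and ochre 17%, on the ground that "Dosing keeps partner low for most of the run". The simulation gives teal 23.8%, red 18.1%, green 17.5% and ochre 17.5%, so teal leads, by 5.7 percentage points over red against a margin of 2 points.

**Two days.** Teal's own readings at 20.0 h, substrate 70% and partner 62%, put the hold at 0.00416 M and the share at 22.1%, against the 23.8% of that flask. The same teal flask read at 2.0 d has 45% of its substrate and 22% of its partner left unbound, so its hold is 0.00448 M and the reckoned share is 11.0%. That flask gives 10.9%.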